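- Isomer of the product A is what you will count when you come, set against target; that share is the selectivity asked for.

| flask | substrate | free catalyst | remark | time |
|---|---|---|---|---|
| blue | 1.5 M | 150 mM | run made earlier |  |
| teal | 3 M | 75 mM | run made earlier |  |
| flask | 3.0 M | 150 mM |  | 6.0 h |

| run | time / h | isomer of the product A / % | target / % | substrate / % |
|---|---|---|---|---|
| blue | 1.00 | 23.2 | 12.0 | 3.8 |
| blue | 2.00 | 24.6 | 4.7 | 0 |
| blue | 3.00 | 24.9 | 3.4 | 0 |
| blue | 4.00 | 24.3 | 3.1 | 0 |
| blue | 5.00 | 26.6 | 3.3 | 0.8 |
| blue | 6.00 | 23.2 | 3.3 | 0 |
| blue | 8.00 | 24.9 | 0.8 | 0 |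
| teal | 0.500 | 26.9 | 29.1 | 6.7 |
| teal | 1.00 | 30.9 | 13.8 | 2.0 |
| teal | 2.00 | 32.7 | 3.1 | 1.3 |
| teal | 4.00 | 32.0 | 2.1 | 0 |
| teal | 8.00 | 31.5 | 2.3 | 0 |

(each reading ± 1 percentage point)

- share of isomer of the product A in isomer of the product A plus target at 12 s
- share of isomer of the product A in isomer of the product A plus target at 6.0 h



- The tails read flat, so replace each by its mean, taken from 3.00 h in blue and from 4.00 h in teal; the mean of target carries a scatter of about 0.38 percentage points.
- My floor ratio φ = 3.57% is target over everything charged that is not isomer of the product A.
- This flask has blue's free catalyst charge, so I take blue's tail, 24.8% isomer of the product A, assuming that doubled substrate leaves the percentage alone, which no run tests.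
- φ then gives a late share of 90.2%.
- Keep the free catalyst at its charge, since my figure comes from blue's tail at that same charge; teal, with half of blue's free catalyst and also twice its substrate, stands higher in isomer of the product A at 4.00 h.
- I give no number for 12 s, since the earliest reading is at 0.500 h.
- The forecast says 38% and 91%: “This is an extrapolation, since no early data exist”.
- The flask gives 1.09% and 88.9%.

    target ⇌ isomer of the product B (K = 24.0, k = 0.0340 /min)
    substrate ⇌ other conformer (K = 0.750, k = 0.0770 /min)
    free catalyst + other conformer → free catalyst + isomer of the product A (k = 2.50 /M/min)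
    2 free catalyst → spent catalyst (k = 0.570 /M/min)
    substrate + free catalyst → free catalyst + target (k = 1.70 /M/min)

- The early forecast stands far above the flask, while the late one lies close.
- This flask ends with 24.2% isomer of the product A, so φ puts target at 2.71%, and the flask holds 3.03%.
- The neighbour, charged with 0.037 M free catalyst, ends with 38.7% isomer of the product A, so φ puts target at 2.19% and the share at 94.6%; that neighbour holds 2.48% target and a share of 94.0%.

(The data are calculated with constants of no real substance.)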